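**Plan**

1. Retrosynthesis: the two isovalerates, the two acetates and the 11,20-epoxide come off first. Then the lactone C19–O7 bond and C6–Cl (chloride opening of a 6,7-epoxide), C5–C6 (Stille), C8–C17 (amide aldol) and C7–C8 (vinyl addition) are cut. The cyclohexane is cut at C13–C14 and C11–C12. C1–C2, C1–C15 and C10–C11 lead back to a butenolide.
2. Forward: butenolide → trisubstituted γ-lactone (C9, C10, C1) → open-chain C14 aldehyde → cyclohexane (key step) → C8 side chain → ten-membered ring by C5–C6 closure → γ-lactone with C6–Cl → acetates, 11,20-epoxide, isovalerates.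
3. Key event: a Mukaiyama aldol–Prins [4+2] annulation of the C14 aldehyde with a vinyl silyl ether and an internal vinylsilane. It is possible because the cyclohexane holds an acetaldehyde-type C13–C12(O) unit between the carbinol carbon C14 and the exocyclic C11=C20 methylene, and because O2, O14 and O12 can sit on one titanium (cis-1,3-diaxial O14/O12).
4. Stereochemistry: C9 from (S)-5-(hydroxymethyl)furan-2(5H)-one; C10 and C1 by anti addition and anti methylation on the lactone; C2 by Felkin–Anh reduction; C14 by 1,3-chelation; C12 by the titanium-bridged chair.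
5. C8 and C17 by a Felkin–Anh, Z-enolate aldol; C7 and C6 by hydroxyl-directed epoxidation of the E-C6=C7 alkene and anti opening by chloride; C11 by epoxidation directed by the axial C12 hydroxyl.

Key step: step 12

Remark: locants are briarane locants of the target (C1 quaternary carbon with methyl C15; C2–C9 ten-membered-ring carbons, C5 bearing methylene C16, C6 Cl, C7 lactone O, C8 OH; C10 ring-fusion CH; C11–C14 cyclohexane carbons, C20 epoxide CH2; C17–C19 lactone carbons, C18 methyl).

**Route**

Step 1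
Reactants: 1 pent-4-ynoic acid
Product: 2 4-iodopent-4-enoic acid
Conditions: NaI, TMSCl, H2O, MeCN, rt
Reagents that add atoms: sodium iodide [Na+].[I-]
Why: HI made in situ should add to the terminal alkyne in the Markovnikov sense (alkyne hydroiodination), which gives the 2-iodo-1-alkene that later serves as the C5 coupling site.

Step 2
Reactants: 3 (S)-5-(hydroxymethyl)furan-2(5H)-one
Product: 4 (S)-5-[(tert-butyldimethylsilyloxy)methyl]furan-2(5H)-one
Conditions: TBSCl, imidazole, DMF, 0 °C to rt
Reagents that add atoms: tert-butyldimethylsilyl chloride CC(C)(C)[Si](C)(C)Cl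
Why: Silyl ether formation on the primary alcohol (O8) leaves the C9 stereocentre of the chiral-pool butenolide untouched.

Step 3
Reactants: 4 (S)-5-[(tert-butyldimethylsilyloxy)methyl]furan-2(5H)-one; 5 (1-bromovinyl)trimethylsilane
Product: 7 (4S,5S)-5-[(tert-butyldimethylsilyloxy)methyl]-4-[1-(trimethylsilyl)vinyl]dihydrofuran-2(3H)-one, via [1-(trimethylsilyl)vinyl]magnesium bromide 6 (not isolated)
Conditions: Mg, THF, rt (5 to 6); CuI (10 mol %), THF, −40 °C, then 4
Reagents that add atoms: none
Why: Copper-catalysed conjugate addition of the Grignard reagent to the butenolide should occur anti to the C9 silyloxymethyl group and so set C10 (4,5-trans lactone).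

Step 4
Reactants: 7 trans-4,5-disubstituted lactone; 2 4-iodopent-4-enoic acid
Product: 9 3-(4-iodopent-4-enoyl) β-keto lactone (acyl trans to the C10 substituent), via 1-(4-iodopent-4-enoyl)imidazole 8 (not isolated)
Conditions: 2, CDI, THF, rt (to 8); 7, LiHMDS (2.1 equiv), THF, −78 °C, then 8, −78 to −20 °C; AcOH
Reagents that add atoms: none
Why: Claisen-type C-acylation of the lactone lithium enolate by the acyl imidazole forms the C1–C2 bond, the second equivalent of base holding the product as its enolate; the C1–H centre formed here is replaced in step 5.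

Step 5
Reactants: 9 β-keto lactone
Product: 10 3-methyl β-keto lactone (quaternary C1, methyl trans to the 1-silylvinyl group)
Conditions: K2CO3, MeI, acetone, rt
Reagents that add atoms: iodomethane CI
Why: C-methylation of the β-keto lactone enolate (enolate alkylation) should take place on the face opposite the neighbouring 1-silylvinyl group on C10, which sets the quaternary C1.

Step 6
Reactants: 10 3-methyl β-keto lactone
Product: 11 β-hydroxy lactone (C2 carbinol)
Conditions: K-Selectride, THF, −78 °C; AcOH at −78 °C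
Reagents that add atoms: none
Why: Non-chelating Felkin–Anh reduction, in which the hydride enters anti to the lactone carbonyl carbon and past the C1 methyl while the C10 branch shields the other face, should set C2 as in the target; the cold acidic quench prevents retro-aldol cleavage.

Step 7
Reactants: 11 β-hydroxy lactone
Product: 12 C2,C9,C14-triol
Conditions: LiBH4, THF, 0 °C to rt
Reagents that add atoms: none
Why: Borohydride reduction of the γ-lactone to the diol opens the ring without touching any stereocentre.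

Step 8
Reactants: 12 C2,C9,C14-triol
Product: 13 C2/C14 4-methoxybenzylidene acetal (free C9 alcohol)
Conditions: 4-MeOC6H4CH(OMe)2, PPTS, CH2Cl2, rt
Reagents that add atoms: 4-methoxybenzaldehyde dimethyl acetal COc1ccc(C(OC)OC)cc1
Why: Acid-catalysed transacetalisation should select the C2/C14 1,3-diol (six-membered 1,3-dioxane) over the seven-membered alternative with O9, and thermodynamic control places the aryl group equatorial, cis to the C3 chain.

Step 9
Reactants: 13 C2/C14 4-methoxybenzylidene acetal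
Product: 14 C9 TBS ether of the acetal
Conditions: TBSOTf, 2,6-lutidine, CH2Cl2, −78 to 0 °C
Reagents that add atoms: tert-butyldimethylsilyl triflate CC(C)(C)[Si](C)(C)OS(=O)(=O)C(F)(F)F
Why: Silylation of the hindered secondary C9 alcohol with the silyl triflate puts a non-chelating group on O9.

Step 10
Reactants: 14 C9 TBS ether of the acetal
Product: 15 C14 primary alcohol with C2 PMB ether
Conditions: DIBAL-H, CH2Cl2, −78 to 0 °C
Reagents that add atoms: none
Why: Regioselective reductive opening of the 4-methoxybenzylidene acetal: aluminium binds the less hindered O14, the C–O14 bond breaks and hydride delivery leaves the PMB ether on O2 and the free primary alcohol at C14.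

Step 11
Reactants: 15 C14 primary alcohol
Product: 16 C14 aldehyde
Conditions: Dess–Martin periodinane, CH2Cl2, rt
Reagents that add atoms: none
Why: Dess–Martin oxidation of the neopentyl primary alcohol gives the aldehyde, which has no α-hydrogen and cannot epimerise.

Step 12
Reactants: 16 C14 aldehyde; 17 trimethyl(vinyloxy)silane
Product: 19 11-methylenecyclohexane-12,14-diol, via C14-hydroxy C12-aldehyde 18 (not isolated)
Conditions: TiCl4 (2.2 equiv), 2,6-di-tert-butyl-4-methylpyridine (0.5 equiv), CH2Cl2, −78 °C; 17 (1.5 equiv) added over 1 h; −78 to −40 °C; aq. NaHCO3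
Reagents that add atoms: none
Why: Proposed new method: TiCl4 closes a six-membered chelate between the C14 aldehyde oxygen and the C2 PMB ether, silyl enol ether 17 adds to C14 in a chelation-controlled Mukaiyama aldol (bond C13–C14), and the titanium aldolate holds the new C12 aldehyde so that the 1-silylvinyl group on C10 attacks it through its silicon-bearing carbon (bond C11–C12, β-silyl cation, loss of the silyl group), which leaves the exocyclic C11=C20 methylene. The closest known reaction type is the Mukaiyama aldol–Prins cascade of alkyl enol ethers with aldehydes terminated by an allylsilane, which gives oxacycles; here it is transposed to a carbocycle and to a vinylsilane terminator, whose ipso substitution by carbon electrophiles is known separately. The cyclohexane closes in a 6-exo-trig cation–olefin cyclisation (carbonyl oxygen and C20 both outside the ring) through a chair with the C2 and C9 chains equatorial on C1 and C10 and the C1 methyl axial. C14 is set by the chelate, in whose chair the C3 chain and C10 are equatorial and the C1 methyl axial, so that the nucleophile enters anti to the methyl (1,3-anti O2/O14); C12 is set by the titanium bridge between O14 and the C12 carbonyl, which forces both oxygens axial and cis. The step needs 17 to add before the internal vinylsilane reacts (a four-membered closure onto C14 is not viable) and ipso rather than terminal attack of the vinylsilane (six- versus seven-membered ring, β-silicon stabilisation). The quaternary C1 next to C14 excludes enolisation of the aldehyde.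

Step 13
Reactants: 19 11-methylenecyclohexane-12,14-diol
Product: 20 12,14-acetonide
Conditions: 2,2-dimethoxypropane, PPTS, CH2Cl2, rt
Reagents that add atoms: 2,2-dimethoxypropane COC(C)(C)OC
Why: Acetonide formation (transacetalisation) on the cis-1,3-diaxial diol protects O12 and O14 together.

Step 14
Reactants: 20 12,14-acetonide
Product: 21 C8 primary alcohol
Conditions: HF·pyridine, pyridine, THF, 0 °C
Reagents that add atoms: none
Why: Buffered HF·pyridine should cleave the primary silyl ether at C8 much faster than the hindered secondary one at C9 (selective desilylation).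

Step 15
Reactants: 21 C8 primary alcohol
Product: 22 C8 aldehyde
Conditions: Dess–Martin periodinane, CH2Cl2, 0 °C to rt
Reagents that add atoms: none
Why: Dess–Martin oxidation gives the α-silyloxy aldehyde under neutral conditions that should not epimerise C9.

Step 16
Reactants: 22 C8 aldehyde; 23 (E)-1,2-bis(tributylstannyl)ethene
Product: 25 C8 allylic alcohol with E-vinylstannane (mixture of C8 epimers), via (E)-2-(tributylstannyl)vinyllithium 24 (not isolated)
Conditions: n-BuLi (0.95 equiv to 23), THF, −78 °C (23 to 24); then 22, −78 °C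
Reagents that add atoms: none
Why: Tin–lithium exchange gives the E-vinyllithium, whose 1,2-addition to the aldehyde at −78 °C should outrun iodine–lithium exchange at C5; the C8 carbinol configuration is irrelevant because step 17 oxidises it.

Step 17
Reactants: 25 C8 allylic alcohol
Product: 26 E-β-stannyl enone (C8 ketone)
Conditions: MnO2, CH2Cl2, rt
Reagents that add atoms: none
Why: Allylic oxidation with manganese dioxide under neutral conditions spares the acid-sensitive vinylstannane.

Step 18
Reactants: 26 E-β-stannyl enone; 27 N,N-dimethylpropanamide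
Product: 30 amide aldol adduct (tertiary C8 alcohol), via lithium (Z)-amide enolate 28 (not isolated), via dichlorocerium (Z)-amide enolate 29 (not isolated)
Conditions: LDA, THF, −78 °C (27 to 28); CeCl3, −78 °C (to 29); then 26, −78 °C; AcOH at −78 °C
Reagents that add atoms: none
Why: Aldol 1,2-addition of the cerium (Z)-amide enolate to the ketone (the β-stannyl group and cerium disfavour conjugate addition and enolisation): Felkin–Anh attack anti to the C9 silyloxy group sets C8, and the Zimmerman–Traxler chair with the C9 branch equatorial sets C17 syn.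

Step 19
Reactants: 30 amide aldol adduct
Product: 31 ten-membered 5(16),6E-diene amide
Conditions: Pd2(dba)3 (10 mol %), Ph3As (40 mol %), NMP, 40 °C, 1 mM
Reagents that add atoms: none
Why: Intramolecular Stille coupling of the vinyl iodide with the E-vinylstannane closes the ten-membered ring at C5–C6 with retention of the E geometry, the two chains being held close as equatorial neighbours on the cyclohexane.

Step 20
Reactants: 31 ten-membered diene amide
Product: 32 6,7-epoxide
Conditions: VO(acac)2 (5 mol %), t-BuOOH, CH2Cl2, 0 °C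
Reagents that add atoms: tert-butyl hydroperoxide CC(C)(C)OO
Why: Vanadium-catalysed hydroxyl-directed epoxidation selects the allylic C6=C7 alkene; with the C8–C9 ring bond roughly perpendicular to the alkene plane the C8 hydroxyl should deliver oxygen to the face opposite C9, which sets C7 (trans epoxide).

Step 21
Reactants: 32 6,7-epoxide
Product: 34 chloro γ-lactone (C2 PMB ether, C9 TBS ether, acetonide), via 6-chloro-7-hydroxy amide 33 (not isolated)
Conditions: ClTi(OiPr)3, CH2Cl2, −20 to 0 °C; then AcOH (5 equiv), toluene, 40 °C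
Reagents that add atoms: chlorotitanium triisopropoxide CC(C)O[Ti](Cl)(OC(C)C)OC(C)C
Why: Titanium-assisted opening of the 2,3-epoxy alcohol by chloride at its C3 position (C6, also allylic) should proceed with inversion and set the C6–Cl/C7–O anti relationship, and the freed C7 hydroxyl then lactonises onto the amide under mild acid (γ-lactone formation, trans-fused).

Step 22
Reactants: 34 chloro γ-lactone
Product: 35 C2 alcohol
Conditions: DDQ, CH2Cl2/pH 7 buffer, 0 °C
Reagents that add atoms: none
Why: Oxidative cleavage of the PMB ether by DDQ frees the C2 hydroxyl and leaves the isolated alkenes, the allylic chloride and the other protecting groups intact.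

Step 23
Reactants: 35 C2 alcohol
Product: 36 C2,C9-diol
Conditions: HF·pyridine, THF, 0 °C to rt
Reagents that add atoms: none
Why: Desilylation with HF·pyridine frees the C9 hydroxyl under weakly acidic conditions that should avoid translactonisation and keep the acetonide.

Step 24
Reactants: 36 C2,C9-diol
Product: 37 2,9-diacetate acetonide
Conditions: Ac2O, DMAP (cat.), pyridine, rt
Reagents that add atoms: acetic anhydride CC(=O)OC(C)=O
Why: DMAP-catalysed acetylation esterifies the two secondary alcohols at C2 and C9, while the hindered tertiary C8 hydroxyl should not react.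

Step 25
Reactants: 37 2,9-diacetate acetonide
Product: 38 2,9-diacetate 12,14-diol
Conditions: AcOH/H2O (4:1), 40 °C
Reagents that add atoms: none
Why: Mild aqueous acid hydrolyses the acetonide (acetal hydrolysis) and leaves the acetates, the lactone and the allylic chloride.

Step 26
Reactants: 38 2,9-diacetate 12,14-diol
Product: 39 11,20-epoxy 12,14-diol 2,9-diacetate
Conditions: VO(acac)2 (5 mol %), t-BuOOH, CH2Cl2, 0 °C to rt
Reagents that add atoms: tert-butyl hydroperoxide CC(C)(C)OO
Why: Vanadium-catalysed epoxidation directed by the axial allylic C12 hydroxyl (supported by the axial C14 hydroxyl) should deliver oxygen only to the C11=C20 methylene, from the face of O12, which sets C11 with the oxygen equatorial and cis to O12; the C5=C16 alkene has no directing hydroxyl.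

Step 27
Reactants: 39 11,20-epoxy 12,14-diol 2,9-diacetate
Product: 40 CNP0238609.2 (target)
Conditions: isovaleric anhydride, DMAP, Et3N, CH2Cl2, rt to 40 °C
Reagents that add atoms: 3-methylbutanoic anhydride CC(C)CC(=O)OC(=O)CC(C)C
Why: DMAP-catalysed acylation with isovaleric anhydride esterifies the two secondary hydroxyls at C12 and C14 and should leave the tertiary C8 hydroxyl free, which completes the target.

**Compound list**

1 | pent-4-ynoic acid | C#CCCC(=O)O | starting material
2 | 4-iodopent-4-enoic acid | C=C(I)CCC(=O)O | intermediate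
3 | (S)-5-(hydroxymethyl)furan-2(5H)-one | O=C1C=C[C@@H](CO)O1 | starting material
4 | (S)-5-[(tert-butyldimethylsilyloxy)methyl]furan-2(5H)-one | O=C1C=C[C@@H](CO[Si](C)(C)C(C)(C)C)O1 | intermediate
5 | (1-bromovinyl)trimethylsilane | C=C(Br)[Si](C)(C)C | starting material
6 | [1-(trimethylsilyl)vinyl]magnesium bromide | C=C([Mg]Br)[Si](C)(C)C | intermediate
7 | (4S,5S)-5-[(tert-butyldimethylsilyloxy)methyl]-4-[1-(trimethylsilyl)vinyl]dihydrofuran-2(3H)-one (4,5-trans) | O=C1C[C@H](C(=C)[Si](C)(C)C)[C@@H](CO[Si](C)(C)C(C)(C)C)O1 | intermediate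
8 | 1-(4-iodopent-4-enoyl)imidazole | C=C(I)CCC(=O)n1ccnc1 | intermediate
9 | 3-(4-iodopent-4-enoyl) derivative of 7 (β-keto lactone, 3,4-trans) | O=C1[C@@H](C(=O)CCC(I)=C)[C@H](C(=C)[Si](C)(C)C)[C@@H](CO[Si](C)(C)C(C)(C)C)O1 | intermediate
10 | 3-methyl-3-(4-iodopent-4-enoyl) lactone (quaternary C1, methyl trans to the 1-silylvinyl group) | O=C1[C@](C)(C(=O)CCC(I)=C)[C@H](C(=C)[Si](C)(C)C)[C@@H](CO[Si](C)(C)C(C)(C)C)O1 | intermediate
11 | 3-(1-hydroxy-4-iodopent-4-enyl)-3-methyl lactone (C2 carbinol, O2 on the side of the C1 methyl in the C14–C1–C2–C3 zigzag) | O=C1[C@](C)([C@@H](O)CCC(I)=C)[C@H](C(=C)[Si](C)(C)C)[C@@H](CO[Si](C)(C)C(C)(C)C)O1 | intermediate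
12 | open-chain triol (C14 CH2OH, C2 OH, C9 OH; C8 OTBS, C5 vinyl iodide, C11 vinylsilane) | OC[C@](C)([C@@H](O)CCC(I)=C)[C@H](C(=C)[Si](C)(C)C)[C@H](O)CO[Si](C)(C)C(C)(C)C | intermediate
13 | 2-(4-methoxyphenyl)-1,3-dioxane across O2/O14 of 12 (aryl and C3 chain cis, equatorial; free C9 OH) | COc1ccc(cc1)[C@@H]2OC[C@@](C)([C@H](C(=C)[Si](C)(C)C)[C@H](O)CO[Si](C)(C)C(C)(C)C)[C@H](CCC(I)=C)O2 | intermediate
14 | C9 tert-butyldimethylsilyl ether of 13 | COc1ccc(cc1)[C@@H]2OC[C@@](C)([C@H](C(=C)[Si](C)(C)C)[C@H](O[Si](C)(C)C(C)(C)C)CO[Si](C)(C)C(C)(C)C)[C@H](CCC(I)=C)O2 | intermediate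
15 | C14 primary alcohol with C2 PMB ether and C8, C9 TBS ethers | OC[C@](C)([C@@H](OCc1ccc(OC)cc1)CCC(I)=C)[C@H](C(=C)[Si](C)(C)C)[C@H](O[Si](C)(C)C(C)(C)C)CO[Si](C)(C)C(C)(C)C | intermediate
16 | C14 aldehyde (α-quaternary C1, β-PMB ether at C2, vinylsilane at C11) | O=C[C@](C)([C@@H](OCc1ccc(OC)cc1)CCC(I)=C)[C@H](C(=C)[Si](C)(C)C)[C@H](O[Si](C)(C)C(C)(C)C)CO[Si](C)(C)C(C)(C)C | intermediate
17 | trimethyl(vinyloxy)silane | C=CO[Si](C)(C)C | starting material
18 | C14-hydroxy C12-aldehyde (aldol adduct, O14 anti to O2; titanium alkoxide in the flask) | O=CC[C@H](O)[C@](C)([C@@H](OCc1ccc(OC)cc1)CCC(I)=C)[C@H](C(=C)[Si](C)(C)C)[C@H](O[Si](C)(C)C(C)(C)C)CO[Si](C)(C)C(C)(C)C | intermediate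
19 | 1-methyl-11-methylenecyclohexane-12,14-diol (cis-diaxial diol; C1 side chain 1-(PMB-oxy)-4-iodopent-4-enyl, C10 side chain 1,2-bis(TBS-oxy)ethyl) | C=C(I)CC[C@H](OCc1ccc(OC)cc1)[C@@]2(C)[C@@H](O)C[C@@H](O)C(=C)[C@@H]2[C@H](O[Si](C)(C)C(C)(C)C)CO[Si](C)(C)C(C)(C)C | intermediate
20 | 12,14-acetonide of 19 | C=C(I)CC[C@H](OCc1ccc(OC)cc1)[C@@]2(C)[C@@H]3C[C@@H](OC(C)(C)O3)C(=C)[C@@H]2[C@H](O[Si](C)(C)C(C)(C)C)CO[Si](C)(C)C(C)(C)C | intermediate
21 | C8 primary alcohol (C9 TBS ether kept) | C=C(I)CC[C@H](OCc1ccc(OC)cc1)[C@@]2(C)[C@@H]3C[C@@H](OC(C)(C)O3)C(=C)[C@@H]2[C@H](O[Si](C)(C)C(C)(C)C)CO | intermediate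
22 | C8 aldehyde | C=C(I)CC[C@H](OCc1ccc(OC)cc1)[C@@]2(C)[C@@H]3C[C@@H](OC(C)(C)O3)C(=C)[C@@H]2[C@H](O[Si](C)(C)C(C)(C)C)C=O | intermediate
23 | (E)-1,2-bis(tributylstannyl)ethene | CCCC[Sn](CCCC)(CCCC)/C=C/[Sn](CCCC)(CCCC)CCCC | starting material
24 | (E)-2-(tributylstannyl)vinyllithium | [Li]/C=C/[Sn](CCCC)(CCCC)CCCC | intermediate
25 | C8 allylic alcohol with (E)-2-(tributylstannyl)vinyl group (C8 epimers) | C=C(I)CC[C@H](OCc1ccc(OC)cc1)[C@@]2(C)[C@@H]3C[C@@H](OC(C)(C)O3)C(=C)[C@@H]2[C@H](O[Si](C)(C)C(C)(C)C)C(O)/C=C/[Sn](CCCC)(CCCC)CCCC | intermediate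
26 | (E)-β-stannyl enone (C8 ketone) | C=C(I)CC[C@H](OCc1ccc(OC)cc1)[C@@]2(C)[C@@H]3C[C@@H](OC(C)(C)O3)C(=C)[C@@H]2[C@H](O[Si](C)(C)C(C)(C)C)C(=O)/C=C/[Sn](CCCC)(CCCC)CCCC | intermediate
27 | N,N-dimethylpropanamide | CCC(=O)N(C)C | starting material
28 | lithium (Z)-enolate of N,N-dimethylpropanamide | C/C=C(\O[Li])N(C)C | intermediate
29 | dichlorocerium (Z)-enolate of N,N-dimethylpropanamide | C/C=C(\O[Ce](Cl)Cl)N(C)C | intermediate
30 | amide aldol adduct (tertiary C8 alcohol, C17 methyl syn, E-vinylstannane, C5 vinyl iodide) | C=C(I)CC[C@H](OCc1ccc(OC)cc1)[C@@]2(C)[C@@H]3C[C@@H](OC(C)(C)O3)C(=C)[C@@H]2[C@H](O[Si](C)(C)C(C)(C)C)[C@@](O)(/C=C/[Sn](CCCC)(CCCC)CCCC)[C@@H](C)C(=O)N(C)C | intermediate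
31 | ten-membered-ring 5(16),6E-diene with C8 OH and C17 dimethylamide side chain | C1C[C@H](OCc3ccc(OC)cc3)[C@@]2(C)[C@@H]4C[C@@H](OC(C)(C)O4)C(=C)[C@@H]2[C@H](O[Si](C)(C)C(C)(C)C)[C@](O)([C@@H](C)C(=O)N(C)C)/C=C/C1=C | intermediate
32 | trans-6,7-epoxide of 31 (oxygen on the face opposite C9) | C1C[C@H](OCc3ccc(OC)cc3)[C@@]2(C)[C@@H]4C[C@@H](OC(C)(C)O4)C(=C)[C@@H]2[C@H](O[Si](C)(C)C(C)(C)C)[C@](O)([C@@H](C)C(=O)N(C)C)[C@H]5O[C@@H]5C1=C | intermediate
33 | 6-chloro-7,8-dihydroxy amide (Cl and O7 anti) | C1C[C@H](OCc3ccc(OC)cc3)[C@@]2(C)[C@@H]4C[C@@H](OC(C)(C)O4)C(=C)[C@@H]2[C@H](O[Si](C)(C)C(C)(C)C)[C@](O)([C@@H](C)C(=O)N(C)C)[C@@H](O)[C@@H](Cl)C1=C | intermediate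
34 | chloro γ-lactone with C2 PMB ether, C9 TBS ether and 12,14-acetonide | C=C1CC[C@H](OCc5ccc(OC)cc5)[C@@]2(C)[C@@H]4C[C@@H](OC(C)(C)O4)C(=C)[C@@H]2[C@H](O[Si](C)(C)C(C)(C)C)[C@]3(O)[C@@H](C)C(=O)O[C@H]3[C@H]1Cl | intermediate
35 | C2 alcohol (C9 TBS ether, acetonide) | C=C1CC[C@H](O)[C@@]2(C)[C@@H]4C[C@@H](OC(C)(C)O4)C(=C)[C@@H]2[C@H](O[Si](C)(C)C(C)(C)C)[C@]3(O)[C@@H](C)C(=O)O[C@H]3[C@H]1Cl | intermediate
36 | C2,C9-diol (acetonide) | C=C1CC[C@H](O)[C@@]2(C)[C@@H]4C[C@@H](OC(C)(C)O4)C(=C)[C@@H]2[C@H](O)[C@]3(O)[C@@H](C)C(=O)O[C@H]3[C@H]1Cl | intermediate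
37 | 2,9-diacetate 12,14-acetonide | C=C1CC[C@H](OC(C)=O)[C@@]2(C)[C@@H]4C[C@@H](OC(C)(C)O4)C(=C)[C@@H]2[C@H](OC(C)=O)[C@]3(O)[C@@H](C)C(=O)O[C@H]3[C@H]1Cl | intermediate
38 | 2,9-diacetate 12,14-diol with 11(20)-methylene | C=C1CC[C@H](OC(C)=O)[C@@]2(C)[C@@H](O)C[C@@H](O)C(=C)[C@@H]2[C@H](OC(C)=O)[C@]3(O)[C@@H](C)C(=O)O[C@H]3[C@H]1Cl | intermediate
39 | 11,20-epoxy 12,14-diol 2,9-diacetate | C=C1CC[C@H](OC(C)=O)[C@@]2(C)[C@@H](O)C[C@@H](O)[C@]3(CO3)[C@@H]2[C@H](OC(C)=O)[C@]2(O)[C@@H](C)C(=O)O[C@H]2[C@H]1Cl | intermediate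
40 | CNP0238609.2 | C=C1CC[C@H](OC(C)=O)[C@@]2(C)[C@@H](OC(=O)CC(C)C)C[C@@H](OC(=O)CC(C)C)[C@]3(CO3)[C@@H]2[C@H](OC(C)=O)[C@]2(O)[C@@H](C)C(=O)O[C@H]2[C@H]1Cl | target

**Summary**

Total step count: 27. Longest linear sequence: 26 steps (3 to 40, steps 2–27).

Steps most likely to fail:

1. Step 12 (Proposed new method). The intermediate C12 aldehyde may be captured by a second molecule of 17 before ring closure, the vinylsilane may react through its terminal carbon (seven-membered closure), or chelate control at C14 may be incomplete. The fallback uses known chemistry, sets out from 16 and comes back at 19. A TiCl4-mediated, chelation-controlled Mukaiyama aldol of 16 with 1,1-bis(trimethylsilyloxy)ethene should give the β-hydroxy acid F1. TESCl and imidazole give the bis-triethylsilyl derivative F2. Oxalyl chloride with catalytic DMF converts the silyl ester into the acid chloride F3. SnCl4 at −78 °C should then bring about the intramolecular Friedel–Crafts ipso-acylation of the vinylsilane to the 2-methylenecyclohexanone F4. Luche reduction, in which the axial C14 silyloxy group blocks the axial path, should give the axial C12 alcohol F5, and AcOH/THF/H2O removes the triethylsilyl group to give 19.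

2. Step 19. Closure of the ten-membered diene may be slower than protodestannylation or intermolecular coupling. The fallback sets out from 22 and comes back at 31. Vinylmagnesium bromide gives the allylic alcohol F6, Dess–Martin oxidation gives the vinyl ketone F7, and the cerium enolate 29 gives the aldol adduct F8 under the same stereocontrol as in step 18. An intramolecular Heck reaction (Pd(OAc)2, P(o-tol)3, Ag2CO3, MeCN, high dilution) then joins C5 to the terminal alkene carbon and gives 31 after β-hydride elimination.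

3. Step 21. Chloride may enter with allylic transposition (SN2′ at C16) or after ionisation of the vinyl epoxide, with loss of regio- or stereocontrol at C6. The fallback sets out from 31, bypasses 32 and comes back at 34. Direct anti chlorolactonisation of the E-C6=C7 alkene with 1,3-dichloro-5,5-dimethylhydantoin in MeCN should let the amide oxygen close on C7 to give the iminium lactone chloride F9, which is hydrolysed on aqueous work-up to 34.

Further compounds
F1 | step 12 | β-hydroxy acid (C12 carboxylic acid, C14 OH) | OC(=O)C[C@H](O)[C@](C)([C@@H](OCc1ccc(OC)cc1)CCC(I)=C)[C@H](C(=C)[Si](C)(C)C)[C@H](O[Si](C)(C)C(C)(C)C)CO[Si](C)(C)C(C)(C)C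
F2 | step 12 | triethylsilyl ester of the C14 triethylsilyl ether | CC[Si](CC)(CC)OC(=O)C[C@H](O[Si](CC)(CC)CC)[C@](C)([C@@H](OCc1ccc(OC)cc1)CCC(I)=C)[C@H](C(=C)[Si](C)(C)C)[C@H](O[Si](C)(C)C(C)(C)C)CO[Si](C)(C)C(C)(C)C
F3 | step 12 | C12 acid chloride with C14 triethylsilyl ether | ClC(=O)C[C@H](O[Si](CC)(CC)CC)[C@](C)([C@@H](OCc1ccc(OC)cc1)CCC(I)=C)[C@H](C(=C)[Si](C)(C)C)[C@H](O[Si](C)(C)C(C)(C)C)CO[Si](C)(C)C(C)(C)C
F4 | step 12 | 11-methylenecyclohexan-12-one with C14 triethylsilyl ether | C=C(I)CC[C@H](OCc1ccc(OC)cc1)[C@@]2(C)[C@@H](O[Si](CC)(CC)CC)CC(=O)C(=C)[C@@H]2[C@H](O[Si](C)(C)C(C)(C)C)CO[Si](C)(C)C(C)(C)C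
F5 | step 12 | axial C12 alcohol with C14 triethylsilyl ether | C=C(I)CC[C@H](OCc1ccc(OC)cc1)[C@@]2(C)[C@@H](O[Si](CC)(CC)CC)C[C@@H](O)C(=C)[C@@H]2[C@H](O[Si](C)(C)C(C)(C)C)CO[Si](C)(C)C(C)(C)C
F6 | step 19 | C8 allylic alcohol with vinyl group (C8 epimers) | C=C(I)CC[C@H](OCc1ccc(OC)cc1)[C@@]2(C)[C@@H]3C[C@@H](OC(C)(C)O3)C(=C)[C@@H]2[C@H](O[Si](C)(C)C(C)(C)C)C(O)C=C
F7 | step 19 | vinyl ketone (C8 ketone) | C=C(I)CC[C@H](OCc1ccc(OC)cc1)[C@@]2(C)[C@@H]3C[C@@H](OC(C)(C)O3)C(=C)[C@@H]2[C@H](O[Si](C)(C)C(C)(C)C)C(=O)C=C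
F8 | step 19 | amide aldol adduct with vinyl group at C8 | C=C(I)CC[C@H](OCc1ccc(OC)cc1)[C@@]2(C)[C@@H]3C[C@@H](OC(C)(C)O3)C(=C)[C@@H]2[C@H](O[Si](C)(C)C(C)(C)C)[C@@](O)(C=C)[C@@H](C)C(=O)N(C)C
F9 | step 21 | iminium lactone chloride (C19 dimethyliminium, C6 chloride) | C=C1CC[C@H](OCc5ccc(OC)cc5)[C@@]2(C)[C@@H]4C[C@@H](OC(C)(C)O4)C(=C)[C@@H]2[C@H](O[Si](C)(C)C(C)(C)C)[C@]3(O)[C@@H](C)C(=[N+](C)C)O[C@H]3[C@H]1Cl.[Cl-]
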